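The numbers in the tables are simulated on assumed constants; noise was put on by code.

the same everywhere: G 2.5 mol%; L 0.44 mM
- Saturday's: J 0.050 M; X 0.050 M; Z 2.5 equiv; temperature 79 °C; run made earlier
- Tuesday's: J 0.20 M; X 0.20 M; Z 2.5 equiv; temperature 87 °C; run made earlier
- elm: J 0.10 M; X 0.10 M; Z 2.50 equiv; temperature 75 °C; time 4.0 h
- oak: J 0.10 M; X 0.10 M; Z 2.50 equiv; temperature 90 °C; time 4.0 h
- cedar: J 0.10 M; X 0.10 M; Z 2.50 equiv; at 90 °C until 80 min, from then on at 75 °C; time 4.0 h

| run | time / h | Q / % | D / % |
|---|---|---|---|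
| Saturday's | 0.250 | 3.0 | 2.5 |
| Saturday's | 0.667 | 9.6 | 5.2 |
| Saturday's | 1.33 | 17.2 | 6.6 |
| Saturday's | 2.00 | 22.8 | 10.0 |
| Saturday's | 3.00 | 29.1 | 11.0 |
| Saturday's | 4.00 | 36.4 | 12.8 |
| Saturday's | 5.00 | 40.3 | 13.1 |
| Tuesday's | 0.333 | 49.2 | 25.0 |
| Tuesday's | 0.667 | 62.0 | 29.7 |
| Tuesday's | 1.00 | 63.5 | 29.1 |
| Tuesday's | 1.50 | 64.6 | 31.8 |
| Tuesday's | 2.00 | 67.7 | 34.0 |
| Tuesday's | 3.00 | 65.6 | 32.4 |

(scatter of a reading: 1 percentage point)

- G is single-handed; J and X are mirror images of each other, charged as a racemate, each of them at the stated concentration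
- an excess is the difference of the two amounts in percent of their sum
- an excess is below zero if the other one leads

- the flask that comes out highest in excess of Q over D, or "all alike" when all lie within 1.5 percentage points (elm / oak / cedar / all alike)
- excess of Q over D at the end, elm
- excess of Q over D at the end, oak
- excess of Q over D at the end, cedar

Tuesday's last reading has Q at 65.6 % and D at 32.4 %, and J was half of the charge, so J and X must turn into each other.

Pooled, Saturday's readings give 2.59 for the selectivity factor s, the rate into Q over the rate into D at one moment. Tuesday's give 2.05. The excess is then (s − 1)/(s + 1): 44.3 % and 34.4 %.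

Does s drift? I climb the time scales.

I put the exchange of J and X on the first rung. Tuesday's [Q]/[D] reads 1.97 at the first reading and 2.02 at the last, so I take [J] = [X] throughout. Saturday's ratio climbs to 3.08, but its first D is 2.5 % with a scatter of 1 percentage point, so I pool.

Next comes uptake. Tuesday's flask has 74.2 % in product at 0.333 h, Saturday's 49.2 % at 4.00 h.

Last comes the tail, which I take to add amount at a steady s. I assume concentration enters both rates alike, which leaves temperature.

So I commit to elm near 44.3 % and oak near 34.4 %, with elm the higher by more than the margin. I expect cedar as a weighted mean of the two, between them.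

The forecast says elm, with 46 % for elm, 31 % for oak and 32 % for cedar, on the ground that “slow, dilute, cooler conditions favour Q”. Its elm stands above mine, its oak below.

The flasks give 44.2 % for elm, 34.4 % for oak and 36.0 % for cedar, so elm is highest.

    Z + G + J → G + Q (k = 1.30 L² mol⁻² s⁻¹, Ea = 40.0 kJ mol⁻¹)
    Z + G + X → G + D (k = 0.630 L² mol⁻² s⁻¹, Ea = 57.0 kJ mol⁻¹)
    J ⇌ X (k = 0.0160 s⁻¹, Ea = 95.0 kJ mol⁻¹)
    G + L → E (k = 7.90 L mol⁻¹ s⁻¹, Ea = 60.0 kJ mol⁻¹)
    (constants at 90 °C)

In elm, L stands at 0 % by 2.00 h, with G at 82.4 % and E at 17.6 %, and the steps into Q and D run on with that G. Meanwhile J and X stand level, 7.55 % and 7.62 % at 4.00 h, with a relaxation half-life of 1.40 min against 2.2 h for Z by the step to Q at 0.728 h. In elm the ratio of the two rates at the start is 2.6, and the end excess of 44.2 % means [Q]/[D] = 2.58.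

On a further flask, like elm but with 0.62 mol% of G, my s of 2.59 again gives about 44.3 %. That flask gives 44.8 %, with Q 20.3 % and D 7.74 %, while J stands at 36.0 % and X at 36.0 %.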